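**Plan**

1. Retrosynthesis: the C6–C6' biaryl bond is cut first (Suzuki–Miyaura) into two monomers that differ only at C4; the 4S monomer goes back to the 4R one by C4 inversion, and both go back to one 3-O-benzyl flavanone.
2. Ring C of that flavanone is cut at O1–C8a and at C2–C3, leaving a 2-fluoroaryl α-benzyloxy ketone (ring A with C3 and C4) and 4-(benzyloxy)benzaldehyde (C2 with ring B).
3. Enabling feature: C4 of ring C, a carbinol in the target, is carried as a ketone ortho to C8a; it acidifies C3–H and makes F–C8a=C4a–C4=O a vinylogous acyl fluoride, so one base treatment forms C2–C3 (aldol) and O1–C8a (SNAr).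
4. Forward order: ring A ketone from 3-fluorocatechol, ring C closure, ketone reduction, C6 bromination, borylation of one half and C4 inversion of the other, biaryl coupling, hydrogenolysis of all benzyl ethers.
5. Stereochemistry: ring closure gives a racemic, C3-epimerizable ketone; asymmetric transfer hydrogenation with the (S,S) catalyst sets C4 (R), funnels C3 to the 3,4-cis alcohol by dynamic epimerization and selects the 2R enantiomer by kinetic resolution; Mitsunobu inversion gives the 4S half.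

Key step: step 4

Remark: flavan numbering (O1, C2, C3, C4, C4a, C5 to C8, C8a) is used for all bicyclic compounds; compounds 1, 4 and 7 are taken as commercial.

**Route**

Step 1
Reactants: 1 3-fluorobenzene-1,2-diol
Product: 2 1,2-bis(benzyloxy)-3-fluorobenzene
Conditions: BnBr, K2CO3, DMF, 60 °C
Reagents that add atoms: benzyl bromide, BrCc1ccccc1
Why: Williamson ether synthesis, in which both phenoxides are alkylated by benzyl bromide under carbonate conditions and no stereocentre is formed.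

Step 2
Reactants: 2 1,2-bis(benzyloxy)-3-fluorobenzene
Product: 3 1,2-bis(benzyloxy)-4-bromo-3-fluorobenzene
Conditions: NBS, MeCN, 0 °C to rt, dark
Reagents that add atoms: N-bromosuccinimide, O=C1CCC(=O)N1Br
Why: Electrophilic aromatic bromination should go para to the unhindered C1 benzyloxy group (the position next to fluorine), because the C2 benzyloxy group is flanked on both sides and twisted out of conjugation, and fluorine directs ortho.

Step 3
Reactants: 3 1,2-bis(benzyloxy)-4-bromo-3-fluorobenzene, 4 2-(benzyloxy)-N-methoxy-N-methylacetamide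
Product: 6 2-(benzyloxy)-1-[3,4-bis(benzyloxy)-2-fluorophenyl]ethan-1-one, via arylmagnesium chloride 5 (not isolated)
Conditions: i-PrMgCl·LiCl, THF, 0 °C; then 4, 0 °C to rt; aq. NH4Cl
Reagents that add atoms: none
Why: Bromine–magnesium exchange with the turbo-Grignard reagent gives an ortho-fluoroarylmagnesium species that is stable below room temperature and acylates the amide only once, because the chelated tetrahedral adduct persists until work-up (Weinreb ketone synthesis).

Step 4
Reactants: 6 2-(benzyloxy)-1-[3,4-bis(benzyloxy)-2-fluorophenyl]ethan-1-one, 7 4-(benzyloxy)benzaldehyde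
Product: 9 rac-(2R,3R)-3,7,8-tris(benzyloxy)-2-[4-(benzyloxy)phenyl]-2,3-dihydro-4H-chromen-4-one, via potassium aldolate 8 (not isolated)
Conditions: KN(SiMe3)2, THF, −78 °C; then 7; then DMF, −78 to 50 °C; aq. NH4Cl
Reagents that add atoms: none
Why: Proposed new method: the potassium enolate of 6 adds reversibly to aldehyde 7 (C2–C3 bond), and the aldolate oxygen O1 then attacks C8a, the fluorine-bearing carbon ortho to the C4 ketone, through a Meisenheimer intermediate whose charge rests on the C4 carbonyl, so that irreversible loss of fluoride drains the aldol equilibrium into the chromanone. The closest known reaction types are tandem addition–SNAr annulations of 2-fluoroaryl ketones (Michael–SNAr and SN2–SNAr sequences) and the closure of 1-(2-fluoroaryl)-1,3-diketones to chromones by O-SNAr; new here is a simple aldolate as the oxygen nucleophile. Ring C closes by 6-endo-trig addition–elimination at the vinylogous acyl fluoride F–C8a=C4a–C4=O. C2 is formed without control (racemate, resolved in step 5), and C3 is set thermodynamically, the α-alkoxy ketone epimerizing under the basic conditions to the 2,3-trans isomer with both substituents equatorial (C3 is set again in step 5). The step needs O-arylation to outrun E1cB dehydration and retro-aldol loss; the aprotic medium, the potassium counter-ion in DMF and the intramolecular, ketone-activated displacement should favour it, and retro-aldol only returns the two components. Regiochemistry is fixed because C8a carries the only fluorine and O3 is blocked as a benzyl ether, so a five-ring closure through O3 cannot occur.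

Step 5
Reactants: 9 rac-(2R,3R)-3,7,8-tris(benzyloxy)-2-[4-(benzyloxy)phenyl]-2,3-dihydro-4H-chromen-4-one
Product: 10 (2R,3R,4R)-3,7,8-tris(benzyloxy)-2-[4-(benzyloxy)phenyl]-3,4-dihydro-2H-chromen-4-ol
Conditions: RuCl(p-cymene)[(S,S)-TsDPEN] (cat.), HCO2H/Et3N (1:2), DMF, 40 °C, until the 2R enantiomer is consumed; recovered 2S ketone re-racemized (DBU) and recycled
Reagents that add atoms: none
Why: Noyori–Ikariya asymmetric transfer hydrogenation, in which the (S,S) catalyst should deliver hydride to the C4 face that gives the 4R carbinol, Et3N keeps C3 epimerizing through the enol so that reduction runs through the cis ketone with hydride anti to the axial 3-benzyloxy group (dynamic kinetic resolution, 3,4-cis), and only the 2R enantiomer has its equatorial 2-aryl group on the matched side (kinetic resolution, 2,4-cis).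

Step 6
Reactants: 10 (2R,3R,4R)-3,7,8-tris(benzyloxy)-2-[4-(benzyloxy)phenyl]-3,4-dihydro-2H-chromen-4-ol
Product: 11 (2R,3R,4R)-3,7,8-tris(benzyloxy)-2-[4-(benzyloxy)phenyl]-6-bromo-3,4-dihydro-2H-chromen-4-ol
Conditions: NBS, NaHCO3, MeCN/CH2Cl2, −10 °C, dark
Reagents that add atoms: N-bromosuccinimide, O=C1CCC(=O)N1Br
Why: Electrophilic aromatic bromination should occur at C6 of ring A, the only free position para to the ring oxygen O1 and ortho to the C7 benzyloxy group, whereas C5 is para only to the twisted C8 benzyloxy group and ring B is a less activated mono-ether; no stereocentre is touched.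

Step 7
Reactants: 11 (2R,3R,4R)-3,7,8-tris(benzyloxy)-2-[4-(benzyloxy)phenyl]-6-bromo-3,4-dihydro-2H-chromen-4-ol
Product: 12 (2R,3R,4R)-3,7,8-tris(benzyloxy)-2-[4-(benzyloxy)phenyl]-6-(4,4,5,5-tetramethyl-1,3,2-dioxaborolan-2-yl)-3,4-dihydro-2H-chromen-4-ol
Conditions: B2pin2, PdCl2(dppf) (cat.), KOAc, 1,4-dioxane, 85 °C
Reagents that add atoms: bis(pinacolato)diboron, CC1(C)OB(OC1(C)C)B1OC(C)(C)C(C)(C)O1
Why: Miyaura borylation (oxidative addition to zerovalent palladium, acetate-assisted transmetallation) converts the aryl bromide into the pinacol boronate and tolerates the free secondary alcohol and the benzyl ethers.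

Step 8
Reactants: 11 (2R,3R,4R)-3,7,8-tris(benzyloxy)-2-[4-(benzyloxy)phenyl]-6-bromo-3,4-dihydro-2H-chromen-4-ol
Product: 13 (2R,3S,4S)-3,7,8-tris(benzyloxy)-2-[4-(benzyloxy)phenyl]-6-bromo-3,4-dihydro-2H-chromen-4-yl 4-nitrobenzoate (2,3-cis-3,4-trans; C3 is untouched and its descriptor changes by the sequence rule only)
Conditions: PPh3, DIAD, 4-nitrobenzoic acid, THF, 0 °C to rt
Reagents that add atoms: 4-nitrobenzoic acid, OC(=O)c1ccc(cc1)[N+](=O)[O-]
Why: Mitsunobu reaction, in which the C4 oxyphosphonium is displaced by 4-nitrobenzoate with inversion to give the 4S ester trans to the axial 3-benzyloxy group, and any ionized benzylic pathway should be attacked from the same face, so both paths converge.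

Step 9
Reactants: 13 (2R,3S,4S)-3,7,8-tris(benzyloxy)-2-[4-(benzyloxy)phenyl]-6-bromo-3,4-dihydro-2H-chromen-4-yl 4-nitrobenzoate
Product: 14 (2R,3R,4S)-3,7,8-tris(benzyloxy)-2-[4-(benzyloxy)phenyl]-6-bromo-3,4-dihydro-2H-chromen-4-ol
Conditions: K2CO3 (cat.), MeOH/THF, rt
Reagents that add atoms: none
Why: Base-catalysed transesterification (Zemplén-type methanolysis) cleaves the acyl–oxygen bond of the activated ester, so the new 4S configuration is retained.

Step 10
Reactants: 12 (2R,3R,4R)-3,7,8-tris(benzyloxy)-2-[4-(benzyloxy)phenyl]-6-(4,4,5,5-tetramethyl-1,3,2-dioxaborolan-2-yl)-3,4-dihydro-2H-chromen-4-ol, 14 (2R,3R,4S)-3,7,8-tris(benzyloxy)-2-[4-(benzyloxy)phenyl]-6-bromo-3,4-dihydro-2H-chromen-4-ol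
Product: 15 (2R,2'R,3R,3'R,4R,4'S)-3,3',7,7',8,8'-hexakis(benzyloxy)-2,2'-bis[4-(benzyloxy)phenyl]-3,3',4,4'-tetrahydro-2H,2'H-[6,6'-bichromene]-4,4'-diol
Conditions: Pd(OAc)2 (cat.), SPhos (cat.), K3PO4, toluene/H2O, 80 °C
Reagents that add atoms: none
Why: Suzuki–Miyaura cross-coupling with the bulky, electron-rich SPhos ligand joins the two ortho-alkoxy aryl partners at C6 and C6', and with one ortho substituent on each ring the biaryl axis rotates freely, so no new stereo-element arises.

Step 11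
Reactants: 15 (2R,2'R,3R,3'R,4R,4'S)-3,3',7,7',8,8'-hexakis(benzyloxy)-2,2'-bis[4-(benzyloxy)phenyl]-3,3',4,4'-tetrahydro-2H,2'H-[6,6'-bichromene]-4,4'-diol
Product: 16 (2R,2'R,3R,3'R,4R,4'S)-2,2'-bis(4-hydroxyphenyl)-3,3',4,4'-tetrahydro-2H,2'H-[6,6'-bichromene]-3,3',4,4',7,7',8,8'-octol
Conditions: H2 (1 atm), Pd(OH)2/C, THF/MeOH, rt, argon during work-up
Reagents that add atoms: none
Why: Catalytic hydrogenolysis should cleave the six aryl and two alkyl benzyl ethers under neutral conditions at room temperature, where the free benzylic C4 carbinols and the ring C–O bonds react much more slowly; no stereocentre is touched.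

**Compound list**

1 | 3-fluorobenzene-1,2-diol (3-fluorocatechol) | Oc1cccc(F)c1O | starting material
2 | 1,2-bis(benzyloxy)-3-fluorobenzene | Fc1cccc(OCc2ccccc2)c1OCc1ccccc1 | intermediate
3 | 1,2-bis(benzyloxy)-4-bromo-3-fluorobenzene | Brc1ccc(OCc2ccccc2)c(OCc2ccccc2)c1F | intermediate
4 | 2-(benzyloxy)-N-methoxy-N-methylacetamide | CON(C)C(=O)COCc1ccccc1 | starting material
5 | [3,4-bis(benzyloxy)-2-fluorophenyl]magnesium chloride | Cl[Mg]c1ccc(OCc2ccccc2)c(OCc2ccccc2)c1F | intermediate (not isolated)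
6 | 2-(benzyloxy)-1-[3,4-bis(benzyloxy)-2-fluorophenyl]ethan-1-one | O=C(COCc1ccccc1)c1ccc(OCc2ccccc2)c(OCc2ccccc2)c1F | intermediate
7 | 4-(benzyloxy)benzaldehyde | O=Cc1ccc(OCc2ccccc2)cc1 | starting material
8 | potassium 2-(benzyloxy)-3-[3,4-bis(benzyloxy)-2-fluorophenyl]-1-[4-(benzyloxy)phenyl]-3-oxopropan-1-olate (equilibrating syn/anti mixture, racemic) | [K+].[O-]C(c1ccc(OCc2ccccc2)cc1)C(OCc1ccccc1)C(=O)c1ccc(OCc2ccccc2)c(OCc2ccccc2)c1F | intermediate (not isolated)
9 | rac-(2R,3R)-3,7,8-tris(benzyloxy)-2-[4-(benzyloxy)phenyl]-2,3-dihydro-4H-chromen-4-one (2,3-trans; 2R,3R enantiomer drawn) | c1cc2c(c(OCc3ccccc3)c1OCc1ccccc1)O[C@H](c1ccc(OCc3ccccc3)cc1)[C@@H](OCc1ccccc1)C2=O | intermediate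
10 | (2R,3R,4R)-3,7,8-tris(benzyloxy)-2-[4-(benzyloxy)phenyl]-3,4-dihydro-2H-chromen-4-ol (2,3-cis-3,4-cis) | c1cc2c(c(OCc3ccccc3)c1OCc1ccccc1)O[C@H](c1ccc(OCc3ccccc3)cc1)[C@H](OCc1ccccc1)[C@@H]2O | intermediate
11 | (2R,3R,4R)-3,7,8-tris(benzyloxy)-2-[4-(benzyloxy)phenyl]-6-bromo-3,4-dihydro-2H-chromen-4-ol | Brc1cc2c(c(OCc3ccccc3)c1OCc1ccccc1)O[C@H](c1ccc(OCc3ccccc3)cc1)[C@H](OCc1ccccc1)[C@@H]2O | intermediate
12 | (2R,3R,4R)-3,7,8-tris(benzyloxy)-2-[4-(benzyloxy)phenyl]-6-(4,4,5,5-tetramethyl-1,3,2-dioxaborolan-2-yl)-3,4-dihydro-2H-chromen-4-ol | CC1(C)OB(OC1(C)C)c1cc2c(c(OCc3ccccc3)c1OCc1ccccc1)O[C@H](c1ccc(OCc3ccccc3)cc1)[C@H](OCc1ccccc1)[C@@H]2O | intermediate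
13 | (2R,3S,4S)-3,7,8-tris(benzyloxy)-2-[4-(benzyloxy)phenyl]-6-bromo-3,4-dihydro-2H-chromen-4-yl 4-nitrobenzoate (2,3-cis-3,4-trans) | Brc1cc2c(c(OCc3ccccc3)c1OCc1ccccc1)O[C@H](c1ccc(OCc3ccccc3)cc1)[C@H](OCc1ccccc1)[C@H]2OC(=O)c1ccc(cc1)[N+](=O)[O-] | intermediate
14 | (2R,3R,4S)-3,7,8-tris(benzyloxy)-2-[4-(benzyloxy)phenyl]-6-bromo-3,4-dihydro-2H-chromen-4-ol (2,3-cis-3,4-trans) | Brc1cc2c(c(OCc3ccccc3)c1OCc1ccccc1)O[C@H](c1ccc(OCc3ccccc3)cc1)[C@H](OCc1ccccc1)[C@H]2O | intermediate
15 | (2R,2'R,3R,3'R,4R,4'S)-3,3',7,7',8,8'-hexakis(benzyloxy)-2,2'-bis[4-(benzyloxy)phenyl]-3,3',4,4'-tetrahydro-2H,2'H-[6,6'-bichromene]-4,4'-diol | c1ccccc1COc1ccc([C@H]2Oc3c(cc(-c4cc5c(c(OCc6ccccc6)c4OCc4ccccc4)O[C@H](c4ccc(OCc6ccccc6)cc4)[C@H](OCc4ccccc4)[C@H]5O)c(OCc4ccccc4)c3OCc3ccccc3)[C@@H](O)[C@H]2OCc2ccccc2)cc1 | intermediate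
16 | (2R,2'R,3R,3'R,4R,4'S)-2,2'-bis(4-hydroxyphenyl)-3,3',4,4'-tetrahydro-2H,2'H-[6,6'-bichromene]-3,3',4,4',7,7',8,8'-octol | Oc1ccc([C@H]2Oc3c(cc(-c4cc5c(c(O)c4O)O[C@H](c4ccc(O)cc4)[C@H](O)[C@H]5O)c(O)c3O)[C@@H](O)[C@H]2O)cc1 | target

**Step count and risks**

Total steps: 11. Longest linear sequence: 10 (steps 1, 2, 3, 4, 5, 6, 8, 9, 10, 11).

Steps most likely to fail:

Step 4 (proposed new method). The aldolate may dehydrate by E1cB to the chalcone, or revert by retro-aldol, faster than it closes onto the electron-rich fluoroarene. The fallback uses known chemistry and closes ring C at O1–C2 instead. It sets out from 6: displacement of fluoride by hydroxide (KOH, DMSO/H2O, 60 °C) gives the 2-hydroxyaryl ketone F1. Claisen–Schmidt condensation of this ketone with 7 (KOH, EtOH, rt) gives the 2'-hydroxy-α-benzyloxychalcone F2. Intramolecular oxa-Michael addition (NaOAc, EtOH, reflux) then closes the ring and returns to the route at 9.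

Step 5. The abundant trans ketone may be reduced before C3 epimerizes, giving the 3,4-trans alcohol, or the catalyst may discriminate poorly between the C2 enantiomers. The fallback sets out from 9: enolization (KN(SiMe3)2, THF, −78 °C) and kinetic protonation (AcOH, −78 °C) on the face anti to the 2-aryl group gives the racemic cis ketone F3. Reduction with NaBH4 (MeOH/THF, −20 °C), hydride entering anti to the axial 3-benzyloxy group, gives the racemic all-cis alcohol F4. Esterification with (S)-2-methoxy-2-phenylacetic acid (DCC, DMAP, CH2Cl2) and separation of the two diastereomeric esters gives the (S)-O-methylmandelate of the 2R,3R,4R alcohol F5. Methanolysis (K2CO3, MeOH) returns to the route at 10.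

Step 11. Over-reduction may occur: the benzylic C4–O bonds may be hydrogenolysed while the hindered C3 benzyl ethers are still being cleaved. The fallback sets out from 15: silylation of both C4 hydroxyls (TBSOTf, 2,6-lutidine, CH2Cl2, −40 °C) gives the bis-silyl ether F6. Hydrogenolysis (H2, Pd(OH)2/C, EtOAc/THF, rt) gives the 4,4'-bis-O-silylated polyphenol F7. Desilylation (Et3N·3HF, THF, rt) returns to the route at 16.

**Further compounds**

F1 | step 4 | 2-(benzyloxy)-1-[3,4-bis(benzyloxy)-2-hydroxyphenyl]ethan-1-one | O=C(COCc1ccccc1)c1ccc(OCc2ccccc2)c(OCc2ccccc2)c1O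
F2 | step 4 | (Z)-2-(benzyloxy)-1-[3,4-bis(benzyloxy)-2-hydroxyphenyl]-3-[4-(benzyloxy)phenyl]prop-2-en-1-one | O=C(/C(OCc1ccccc1)=C/c1ccc(OCc2ccccc2)cc1)c1ccc(OCc2ccccc2)c(OCc2ccccc2)c1O
F3 | step 5 | rac-(2R,3S)-3,7,8-tris(benzyloxy)-2-[4-(benzyloxy)phenyl]-2,3-dihydro-4H-chromen-4-one (2,3-cis; one enantiomer drawn) | c1cc2c(c(OCc3ccccc3)c1OCc1ccccc1)O[C@H](c1ccc(OCc3ccccc3)cc1)[C@H](OCc1ccccc1)C2=O
F4 | step 5 | rac-(2R,3R,4R)-3,7,8-tris(benzyloxy)-2-[4-(benzyloxy)phenyl]-3,4-dihydro-2H-chromen-4-ol (all-cis racemate; one enantiomer drawn) | c1cc2c(c(OCc3ccccc3)c1OCc1ccccc1)O[C@H](c1ccc(OCc3ccccc3)cc1)[C@H](OCc1ccccc1)[C@@H]2O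
F5 | step 5 | (2R,3S,4R)-3,7,8-tris(benzyloxy)-2-[4-(benzyloxy)phenyl]-3,4-dihydro-2H-chromen-4-yl (2S)-2-methoxy-2-phenylacetate (all-cis ring) | c1cc2c(c(OCc3ccccc3)c1OCc1ccccc1)O[C@H](c1ccc(OCc3ccccc3)cc1)[C@H](OCc1ccccc1)[C@@H]2OC(=O)[C@@H](OC)c1ccccc1
F6 | step 11 | 4,4'-bis-O-(tert-butyldimethylsilyl) ether of 15 (configurations as in 15) | c1ccccc1COc1ccc([C@H]2Oc3c(cc(-c4cc5c(c(OCc6ccccc6)c4OCc4ccccc4)O[C@H](c4ccc(OCc6ccccc6)cc4)[C@H](OCc4ccccc4)[C@H]5O[Si](C)(C)C(C)(C)C)c(OCc4ccccc4)c3OCc3ccccc3)[C@@H](O[Si](C)(C)C(C)(C)C)[C@H]2OCc2ccccc2)cc1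
F7 | step 11 | 4,4'-bis-O-(tert-butyldimethylsilyl) ether of 16 (configurations as in 16) | Oc1ccc([C@H]2Oc3c(cc(-c4cc5c(c(O)c4O)O[C@H](c4ccc(O)cc4)[C@H](O)[C@H]5O[Si](C)(C)C(C)(C)C)c(O)c3O)[C@@H](O[Si](C)(C)C(C)(C)C)[C@H]2O)cc1
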